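**Retrosynthetic overview**

1. Last operation: the side-chain tertiary carbinol is released from its TBS ether 17; rings and stereocentres are complete after the key step.
2. Key disconnection (step 10): the aryl ether bond of ring D (carbinol oxygen to C-4 of quinolone E), the C-c–C-3 bond to quinolone E and the ring C ether bond O–C-c are cut together, giving lactol 15 and 4-methoxyquinolone 9.
3. Enabling feature: C-c is bonded both to the vinylogous-acid oxygen of quinolone W (ring C) and to C-3 of a 4-alkoxy-2-quinolone. It therefore ionises to an allyl cation over C-c/C-3/C-4 whose C-4 end is a methoxy-oxocarbenium carbon lying 1,5 to the carbinol oxygen on CMe2.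
4. Lactol 15: C-b and its CMe2OH by aldol of lactone 11 with acetone anti to C-a; C-a by iminium-catalysed Michael addition of quinolone 8 to enal 4; 8 and 9 from 1-bromo-2,3-dimethoxybenzene, methylamine and an aryl malonate.
5. Ring order: quinolone rings, then ring C (as lactol/lactone, a temporary closure), then union with quinolone E, ring D (O–C-4), and ring C re-closed cis.

Key step: step 10

Remark on names: quinolone W is the quinolone written first in the target SMILES and quinolone E the second; ring C is the pyran on W and ring D the gem-dimethylpyran on E; C-a is the CH bearing the CH2CMe2O chain, C-b the ring-fusion CH bearing CMe2, C-c the ring-fusion O–CH.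

Assumption: the cis fusion of rings C and D is taken to be the kinetic result of intramolecular oxygen capture of the ring-D allyl cation (the event presumed in the acid-type dimerisation of the parent pyranoquinolone), so C-c needs no separate control.

**Route**

Step 1
Reactants: 1 2-methylpent-4-en-2-ol
Product: 2 tert-butyldimethyl[(2-methylpent-4-en-2-yl)oxy]silane
Conditions: TBSOTf, 2,6-lutidine, CH2Cl2, 0 °C to rt
Reagents that add atoms: tert-butyldimethylsilyl trifluoromethanesulfonate, CC(C)(C)[Si](C)(C)OS(=O)(=O)C(F)(F)F
Why: Silylation of a tertiary alcohol with a silyl triflate and a hindered pyridine base is standard, and the hindered tertiary TBS ether should later keep this oxygen from capturing the cation of step 10.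

Step 2
Reactants: 2 tert-butyldimethyl[(2-methylpent-4-en-2-yl)oxy]silane, 3 (E)-but-2-enal
Product: 4 (E)-5-[(tert-butyldimethylsilyl)oxy]-5-methylhex-2-enal
Conditions: second-generation Hoveyda–Grubbs catalyst (3 mol%), 3 (5 equiv), CH2Cl2, 40 °C
Reagents that add atoms: none
Why: Olefin cross-metathesis of a terminal alkene with excess crotonaldehyde should give the (E)-enal under thermodynamic control with loss of propene.

Step 3
Reactants: 5 1-bromo-2,3-dimethoxybenzene
Product: 6 2,3-dimethoxy-N-methylaniline
Conditions: MeNH2 (2 M in THF), Pd2(dba)3 (1 mol%), BrettPhos (2.4 mol%), NaOtBu, dioxane, 80 °C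
Reagents that add atoms: methylamine, CN
Why: Buchwald–Hartwig amination with a bulky biarylphosphine is selective for mono-arylation of methylamine and tolerates the ortho-methoxy group.

Step 4
Reactants: 6 2,3-dimethoxy-N-methylaniline, 7 bis(2,4,6-trichlorophenyl) malonate
Product: 8 4-hydroxy-7,8-dimethoxy-1-methylquinolin-2(1H)-one
Conditions: Ph2O, 200 °C
Reagents that add atoms: none
Why: Thermal condensation of an N-alkylaniline with an activated aryl malonate (N-acylation, then acylketene Friedel–Crafts closure at the only free ortho position, para to a methoxy group) is the classical 4-hydroxy-2-quinolone synthesis.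

Step 5
Reactants: 8 4-hydroxy-7,8-dimethoxy-1-methylquinolin-2(1H)-one
Product: 9 4,7,8-trimethoxy-1-methylquinolin-2(1H)-one
Conditions: Me2SO4, K2CO3, acetone, reflux
Reagents that add atoms: dimethyl sulfate, COS(=O)(=O)OC
Why: O-Alkylation of the vinylogous-acid hydroxyl with a hard methylating agent and carbonate base gives the 4-methoxy-2-quinolone, the lactam nitrogen being already substituted.

Step 6
Reactants: 8 4-hydroxy-7,8-dimethoxy-1-methylquinolin-2(1H)-one, 4 (E)-5-[(tert-butyldimethylsilyl)oxy]-5-methylhex-2-enal
Product: 10 (4S)-4-{2-[(tert-butyldimethylsilyl)oxy]-2-methylpropyl}-2-hydroxy-7,8-dimethoxy-6-methyl-2,3,4,6-tetrahydro-5H-pyrano[3,2-c]quinolin-5-one (lactol, anomer mixture)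
Conditions: (R)-2-[diphenyl(trimethylsilyloxy)methyl]pyrrolidine (20 mol%), PhCO2H (20 mol%), CH2Cl2, rt
Reagents that add atoms: none
Why: Iminium-catalysed Michael addition of the 4-hydroxy-2-quinolone C-3 nucleophile to the enal followed by hemiacetalisation (the organocatalytic route known for 4-hydroxycoumarins) sets C-a, because the diphenyl(silyloxy)methyl group of the (R)-catalyst shields one face of the s-trans (E)-iminium ion and C-3 should add to the open face to give the (S) centre.

Step 7
Reactants: 10 lactol from step 6
Product: 11 (4S)-4-{2-[(tert-butyldimethylsilyl)oxy]-2-methylpropyl}-7,8-dimethoxy-6-methyl-3,4-dihydro-2H-pyrano[3,2-c]quinoline-2,5(6H)-dione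
Conditions: PhI(OAc)2 (1.5 equiv), TEMPO (10 mol%), CH2Cl2, rt
Reagents that add atoms: none
Why: TEMPO/PhI(OAc)2 (oxoammonium) oxidation of a lactol to the lactone runs under near-neutral conditions that spare the silyl ether and C-a.

Step 8
Reactants: 11 lactone from step 7, 12 acetone
Product: 14 (3R,4S)-4-{2-[(tert-butyldimethylsilyl)oxy]-2-methylpropyl}-3-(2-hydroxypropan-2-yl)-7,8-dimethoxy-6-methyl-3,4-dihydro-2H-pyrano[3,2-c]quinoline-2,5(6H)-dione, via lithium enolate 13 (not isolated)
Conditions: LiN(SiMe3)2 (1.1 equiv), THF, −78 °C; 12 (3 equiv), −78 °C; AcOH quench at −78 °C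
Reagents that add atoms: none
Why: Aldol addition of the lactone lithium enolate to acetone sets C-b by substrate control, the ketone approaching the enolate face anti to the pseudo-axial C-a substituent to give the 3,4-trans product, and the cold acidic quench forestalls retro-aldol or acyl transfer of the aldolate.

Step 9
Reactants: 14 hydroxy lactone from step 8
Product: 15 (3R,4S)-4-{2-[(tert-butyldimethylsilyl)oxy]-2-methylpropyl}-2-hydroxy-3-(2-hydroxypropan-2-yl)-7,8-dimethoxy-6-methyl-2,3,4,6-tetrahydro-5H-pyrano[3,2-c]quinolin-5-one (lactol, anomer mixture)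
Conditions: iBu2AlH (2.3 equiv), CH2Cl2, −78 °C; aq. potassium sodium tartrate work-up
Reagents that add atoms: none
Why: Partial reduction of a lactone with iBu2AlH at −78 °C should stop at the aluminium hemiacetal and give the lactol on work-up (one equivalent is consumed by the tertiary hydroxyl), with no stereocentre touched.

Step 10
Reactants: 15 lactol from step 9, 9 4,7,8-trimethoxy-1-methylquinolin-2(1H)-one
Product: 17 tert-butyldimethylsilyl ether of the target at the side-chain carbinol (C-a S; C-b S; C-c R), via C-aryl adduct 16 (not isolated)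
Conditions: Sc(OTf)3 (10 mol%), 9 (1.2 equiv), 5 Å MS, CH2Cl2, −20 °C to 35 °C
Reagents that add atoms: none
Why: Proposed new method: the Lewis acid ionises lactol 15 to its oxocarbenium ion, which alkylates C-3 of the vinylogous carbamate 9 (Friedel–Crafts hydroxyalkylation of the C-glycosylation type) to give adduct 16; 16 ionises again at the C-c–O bond because the cation is an allyl cation over C-c, C-3 and C-4 of quinolone E, so that C-4 becomes a methoxy-oxocarbenium carbon to which the free tertiary hydroxyl adds before methanol leaves (a vinylogous transacetalisation whose closest precedent is the acid-catalysed alkoxy exchange of β-alkoxy enones), and this forms the aryl ether bond of ring D. Ring D closes 6-exo-trig onto the C-4 oxocarbenium carbon, and ring C then re-closes 6-exo-trig when the liberated 4-hydroxyl of quinolone W attacks C-c of the ring-D allyl cation. C-c is the only new stereocentre: the nucleophile is tethered through C-b and must attack the cyclic cation axially from the face of its own tether, so only the cis ring fusion should form (the cation trapping known from acid dimerisation of 2,2-dimethylchromenes), and its absolute sense follows from C-b. The step needs C-3 attack by 9 (its most nucleophilic carbon), oxygen attack at C-4 in preference to ionisation of the tertiary alcohol (secured by the mild acid, since C-4 is activated only within the cation, and by the sieves that remove water and methanol), and no capture of the cation by the side-chain oxygen (secured by the hindered tertiary TBS ether). Both ionisations are reversible, so either C-c epimer of 16 should converge on 17.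

Step 11
Reactants: 17 silyl ether from step 10
Product: 18 target, CNP0160874.2
Conditions: Bu4NF (3 equiv), THF, 50 °C
Reagents that add atoms: none
Why: Fluoride cleavage of the tertiary silyl ether under basic, non-ionising conditions should release the side-chain carbinol without reopening ring C.

**Compound list**

1 | 2-methylpent-4-en-2-ol | CC(C)(O)CC=C | starting material
2 | tert-butyldimethyl[(2-methylpent-4-en-2-yl)oxy]silane | CC(C)(CC=C)O[Si](C)(C)C(C)(C)C | intermediate
3 | (E)-but-2-enal (crotonaldehyde) | C/C=C/C=O | starting material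
4 | (E)-5-[(tert-butyldimethylsilyl)oxy]-5-methylhex-2-enal | O=C/C=C/CC(C)(C)O[Si](C)(C)C(C)(C)C | intermediate
5 | 1-bromo-2,3-dimethoxybenzene | COc1cccc(Br)c1OC | starting material
6 | 2,3-dimethoxy-N-methylaniline | CNc1cccc(OC)c1OC | intermediate
7 | bis(2,4,6-trichlorophenyl) malonate | O=C(CC(=O)Oc1c(Cl)cc(Cl)cc1Cl)Oc1c(Cl)cc(Cl)cc1Cl | starting material
8 | 4-hydroxy-7,8-dimethoxy-1-methylquinolin-2(1H)-one | Cn1c(=O)cc(O)c2ccc(OC)c(OC)c21 | intermediate
9 | 4,7,8-trimethoxy-1-methylquinolin-2(1H)-one | Cn1c(=O)cc(OC)c2ccc(OC)c(OC)c21 | intermediate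
10 | (4S)-4-{2-[(tert-butyldimethylsilyl)oxy]-2-methylpropyl}-2-hydroxy-7,8-dimethoxy-6-methyl-2,3,4,6-tetrahydro-5H-pyrano[3,2-c]quinolin-5-one | COc1ccc2c3c(c(=O)n(C)c2c1OC)[C@@H](CC(C)(C)O[Si](C)(C)C(C)(C)C)CC(O)O3 | intermediate
11 | (4S)-4-{2-[(tert-butyldimethylsilyl)oxy]-2-methylpropyl}-7,8-dimethoxy-6-methyl-3,4-dihydro-2H-pyrano[3,2-c]quinoline-2,5(6H)-dione | COc1ccc2c3c(c(=O)n(C)c2c1OC)[C@@H](CC(C)(C)O[Si](C)(C)C(C)(C)C)CC(=O)O3 | intermediate
12 | acetone | CC(C)=O | starting material
13 | lithium enolate of lactone 11 | [Li+].COc1ccc2c3c(c(=O)n(C)c2c1OC)[C@@H](CC(C)(C)O[Si](C)(C)C(C)(C)C)C=C([O-])O3 | intermediate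
14 | (3R,4S)-4-{2-[(tert-butyldimethylsilyl)oxy]-2-methylpropyl}-3-(2-hydroxypropan-2-yl)-7,8-dimethoxy-6-methyl-3,4-dihydro-2H-pyrano[3,2-c]quinoline-2,5(6H)-dione | COc1ccc2c3c(c(=O)n(C)c2c1OC)[C@@H](CC(C)(C)O[Si](C)(C)C(C)(C)C)[C@H](C(C)(C)O)C(=O)O3 | intermediate
15 | (3R,4S)-4-{2-[(tert-butyldimethylsilyl)oxy]-2-methylpropyl}-2-hydroxy-3-(2-hydroxypropan-2-yl)-7,8-dimethoxy-6-methyl-2,3,4,6-tetrahydro-5H-pyrano[3,2-c]quinolin-5-one | COc1ccc2c3c(c(=O)n(C)c2c1OC)[C@@H](CC(C)(C)O[Si](C)(C)C(C)(C)C)[C@H](C(C)(C)O)C(O)O3 | intermediate
16 | C-aryl adduct: ring C lactol carbon carrying the 4,7,8-trimethoxy-1-methyl-2-oxoquinolin-3-yl group (C-c epimers) | COc1ccc2c3c(c(=O)n(C)c2c1OC)[C@@H](CC(C)(C)O[Si](C)(C)C(C)(C)C)[C@H](C(C)(C)O)C(O3)c1c(OC)c2ccc(OC)c(OC)c2n(C)c1=O | intermediate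
17 | tert-butyldimethylsilyl ether of the target at the side-chain carbinol | COc1ccc2c3c(c(=O)n(C)c2c1OC)[C@@H](CC(C)(C)O[Si](C)(C)C(C)(C)C)[C@H]1[C@@H](O3)c2c(c3ccc(OC)c(OC)c3n(C)c2=O)OC1(C)C | intermediate
18 | CNP0160874.2 | COc1ccc2c3c(c(=O)n(C)c2c1OC)[C@@H](CC(C)(C)O)[C@H]1[C@@H](O3)c2c(c3ccc(OC)c(OC)c3n(C)c2=O)OC1(C)C | target

**Step count**

Total steps: 11. Longest linear sequence: 8 steps (5 → 6 → 8 → 10 → 11 → 14 → 15 → 17 → 18).

**Steps most likely to fail**

Step 10 (proposed new method). β-Elimination from the lactol-derived oxocarbenium ion, or aldol-type dehydration of the open hydroxy aldehyde, may outrun the intermolecular Friedel–Crafts step, and proton loss from the allyl cation may erode C-b. The fallback uses known chemistry, sets out from 8 and 15 and returns to the route at 17. Quinolone 8 is converted with POCl3 into 4-chloro-7,8-dimethoxy-1-methylquinolin-2(1H)-one F1. F1 is magnesiated at C-3 with TMPMgCl·LiCl and added at −78 °C to the aldehyde form of 15 (lactol and tertiary hydroxyl first deprotonated with iPrMgCl) to give the open-chain chloro triol F2 as C-c epimers. KOtBu in THF then closes ring D by intramolecular SNAr of the tertiary alkoxide on C-4, chloride leaving, to give the ring-D carbinol F3. Brief treatment of F3 with camphorsulfonic acid in CH2Cl2 ionises the C-c hydroxyl, and the 4-hydroxyl of quinolone W closes ring C cis to give 17.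

Step 8. The enol-lactone enolate may fragment to a ketene with loss of the quinolonoxide, or the lithium aldolate may undergo acyl transfer or retro-aldol cleavage on warming. The fallback sets out from 11 and returns at 14. Lactone 11 is opened with K2CO3 in methanol to the methyl ester F4, so that the enolate chemistry is done on an ordinary ester. The dianion of F4 (LiN(iPr)2, 2.2 equiv, THF, −78 °C) is added to acetone to give the aldol hydroxy ester F5. Acid-catalysed relactonisation of F5 (camphorsulfonic acid, toluene) with loss of methanol, followed by equilibration of C-b with DBU to the trans lactone, gives 14.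

Step 9. The aluminium hemiacetal may collapse at low temperature, because the quinolonoxide is a good leaving group, and the liberated aldehyde would then be over-reduced. The fallback sets out from 14 and returns at 15. Lactone 14 is deliberately reduced through with LiBH4 in THF to the ring-opened primary alcohol F6. Chemoselective oxidation of the primary hydroxyl of F6 with TEMPO/PhI(OAc)2 gives the aldehyde, which closes spontaneously to lactol 15.

Further compounds

F1 | step 10 | 4-chloro-7,8-dimethoxy-1-methylquinolin-2(1H)-one | Cn1c(=O)cc(Cl)c2ccc(OC)c(OC)c21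
F2 | step 10 | open-chain chloro triol (C-c epimers) | COc1ccc2c(O)c(c(=O)n(C)c2c1OC)[C@@H](CC(C)(C)O[Si](C)(C)C(C)(C)C)[C@H](C(C)(C)O)C(O)c1c(Cl)c2ccc(OC)c(OC)c2n(C)c1=O
F3 | step 10 | ring-D carbinol (C-c epimers) | COc1ccc2c(O)c(c(=O)n(C)c2c1OC)[C@@H](CC(C)(C)O[Si](C)(C)C(C)(C)C)[C@H]1C(O)c2c(c3ccc(OC)c(OC)c3n(C)c2=O)OC1(C)C
F4 | step 8 | methyl ester from methanolysis of lactone 11 | COc1ccc2c(O)c(c(=O)n(C)c2c1OC)[C@@H](CC(C)(C)O[Si](C)(C)C(C)(C)C)CC(=O)OC
F5 | step 8 | aldol hydroxy ester (C-b epimers) | COc1ccc2c(O)c(c(=O)n(C)c2c1OC)[C@@H](CC(C)(C)O[Si](C)(C)C(C)(C)C)C(C(C)(C)O)C(=O)OC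
F6 | step 9 | ring-opened primary alcohol | COc1ccc2c(O)c(c(=O)n(C)c2c1OC)[C@@H](CC(C)(C)O[Si](C)(C)C(C)(C)C)[C@H](C(C)(C)O)CO
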